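**Retrosynthetic overview**
1. Target 9 ⇒ mono-methyl ether 8 (O-demethylation, last step) ⇒ aldehyde 6 (Baeyer–Villiger): the formyl group is a latent OH and also the activator for the coupling.
2. Key disconnection: the diaryl ether C–O bond, the only bond between the two halves ⇒ phenol 2 + fluoroaldehyde 4. They are joined intermolecularly by conjugate (Michael-type) addition–elimination (SNAr) at the formyl-conjugated C–F carbon.
3. 2 ⇐ 5-bromo-2-methoxyphenol (OH-directed dibromination); 4 ⇐ 5-bromo-2-fluorobenzaldehyde (bromination ortho to F, meta to CHO). All five bromines are placed on the monocyclic precursors, before the coupling.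
4. Ring order: no ring is formed; both benzene rings are bought intact and only functionalised.

Assumption: the target has no stereocentre and no configurationally stable axis, so it is made as the achiral compound drawn.

**Route**

Step 1
Reactants: 1 5-bromo-2-methoxyphenol
Product: 2 2,3,4-tribromo-6-methoxyphenol
Conditions: Br2 (2.1 equiv), AcOH, 10 °C → rt
Reagents that add atoms: bromine, BrBr
Why: Electrophilic aromatic bromination in which the free OH is the dominant director, so bromine enters its para and ortho positions and the least activated site, ortho to OMe, stays unsubstituted.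

Step 2
Reactants: 3 5-bromo-2-fluorobenzaldehyde
Product: 4 3,5-dibromo-2-fluorobenzaldehyde
Conditions: NBS (1.3 equiv), TFA/conc. H2SO4, 50 °C
Reagents that add atoms: N-bromosuccinimide, O=C1CCC(=O)N1Br
Why: Electrophilic aromatic bromination with acid-activated NBS, strong enough for a deactivated ring, goes to C3 because that is the only free position both ortho to F and meta to CHO.

Step 3
Reactants: 2 2,3,4-tribromo-6-methoxyphenol; 4 3,5-dibromo-2-fluorobenzaldehyde
Product: 6 3,5-dibromo-2-(2,3,4-tribromo-6-methoxyphenoxy)benzaldehyde, via caesium phenoxide 5 (not isolated)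
Conditions: Cs2CO3 (1.5 equiv), DMAc, 100 °C, N2
Reagents that add atoms: none
Why: Nucleophilic aromatic substitution by conjugate (Michael-type) addition–elimination: the phenoxide adds to the C–F carbon, the β-position of the aryl aldehyde, and fluoride is lost, helped by the inductive effect of the ortho and para bromines, while no other halogen in either partner is ortho or para to an acceptor group.

Step 4
Reactants: 6 3,5-dibromo-2-(2,3,4-tribromo-6-methoxyphenoxy)benzaldehyde
Product: 8 3,5-dibromo-2-(2,3,4-tribromo-6-methoxyphenoxy)phenol, via aryl formate 7 (not isolated)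
Conditions: mCPBA (2 equiv), CH2Cl2, 0 °C → rt; then K2CO3 (cat.), MeOH, rt on the crude formate
Reagents that add atoms: meta-chloroperoxybenzoic acid, OOC(=O)c1cccc(Cl)c1
Why: Baeyer–Villiger (Dakin-type) oxidation in which the aryl group, made the better migrating group by its ortho aryloxy donor, shifts to oxygen to give the formate, and mild methanolysis then frees the phenol without touching the methyl ether, the diaryl ether or the C–Br bonds.

Step 5
Reactants: 8 3,5-dibromo-2-(2,3,4-tribromo-6-methoxyphenoxy)phenol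
Product: 9 3,4,5-tribromo-2-(2,4-dibromo-6-hydroxyphenoxy)phenol
Conditions: BBr3 (3 equiv), CH2Cl2, −78 °C → rt; then H2O
Reagents that add atoms: none
Why: Lewis acid mediated O-demethylation, in which BBr3 coordinates the methoxy oxygen and bromide removes the methyl group by SN2, leaves the diaryl ether and aryl bromides intact and gives the achiral target after hydrolytic work-up.

**Compound list**
1 | 5-bromo-2-methoxyphenol | COc1ccc(Br)cc1O | starting material
2 | 2,3,4-tribromo-6-methoxyphenol | COc1cc(Br)c(Br)c(Br)c1O | intermediate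
3 | 5-bromo-2-fluorobenzaldehyde | O=Cc1cc(Br)ccc1F | starting material
4 | 3,5-dibromo-2-fluorobenzaldehyde | O=Cc1cc(Br)cc(Br)c1F | intermediate
5 | caesium 2,3,4-tribromo-6-methoxyphenolate | COc1cc(Br)c(Br)c(Br)c1[O-].[Cs+] | intermediate (not isolated)
6 | 3,5-dibromo-2-(2,3,4-tribromo-6-methoxyphenoxy)benzaldehyde | COc1cc(Br)c(Br)c(Br)c1Oc1c(Br)cc(Br)cc1C=O | intermediate
7 | 3,5-dibromo-2-(2,3,4-tribromo-6-methoxyphenoxy)phenyl formate | COc1cc(Br)c(Br)c(Br)c1Oc1c(Br)cc(Br)cc1OC=O | intermediate (not isolated)
8 | 3,5-dibromo-2-(2,3,4-tribromo-6-methoxyphenoxy)phenol | COc1cc(Br)c(Br)c(Br)c1Oc1c(Br)cc(Br)cc1O | intermediate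
9 | 3,4,5-tribromo-2-(2,4-dibromo-6-hydroxyphenoxy)phenol | Oc1cc(Br)cc(Br)c1Oc1c(O)cc(Br)c(Br)c1Br | target

**Totals**
Total step count: 5. Longest linear sequence: 4 steps (step 1 or step 2, then steps 3, 4, 5).

**Three steps most likely to fail**

Step 3. The SNAr must form a tetra-ortho-substituted diaryl ether from a hindered, weakly nucleophilic phenoxide. The fallback is a hypervalent-iodine O-arylation, which tolerates ortho substitution and leaves C–Br bonds alone; it sets out from 2 and comes back to the route at 9. Commercial 2,4-dibromo-6-methoxyaniline is diazotised (NaNO2, H2SO4/AcOH, 0 °C) to 2,4-dibromo-6-methoxybenzenediazonium hydrogensulfate F1, which with KI gives 1,5-dibromo-2-iodo-3-methoxybenzene F2. Oxidation with mCPBA and TsOH·H2O in MeCN, then trapping with 1,3,5-trimethoxybenzene, gives (2,4-dibromo-6-methoxyphenyl)(2,4,6-trimethoxyphenyl)iodonium 4-methylbenzenesulfonate F3. Phenol 2 is converted with Cs2CO3 into its caesium salt 5 and arylated by the iodonium salt (MeCN, 60 °C; the trimethoxyphenyl group is the non-transferred dummy) to give 1,2,3-tribromo-4-(2,4-dibromo-6-methoxyphenoxy)-5-methoxybenzene F4. BBr3 (CH2Cl2, −78 °C → rt) then cleaves both methyl ethers to give 9.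

Step 4. Hydride migration instead of aryl migration would give the benzoic acid, because the migrating ring carries two bromines. The fallback changes the substrate from aldehyde to methyl ketone, where hydride migration is impossible and aryl outcompetes methyl; it sets out from 6 and comes back at 8. MeMgBr (THF, −78 → 0 °C) gives racemic 1-[3,5-dibromo-2-(2,3,4-tribromo-6-methoxyphenoxy)phenyl]ethan-1-ol F5. Dess–Martin periodinane (CH2Cl2, rt) gives 1-[3,5-dibromo-2-(2,3,4-tribromo-6-methoxyphenoxy)phenyl]ethan-1-one F6. Baeyer–Villiger oxidation with CF3CO3H (TFAA, urea·H2O2, Na2HPO4, CH2Cl2) gives 3,5-dibromo-2-(2,3,4-tribromo-6-methoxyphenoxy)phenyl acetate F7, and K2CO3 in MeOH releases 8.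

Step 2. Electrophilic bromination of a ring that already carries CHO, F and Br is slow, and the aldehyde can be oxidised. The fallback replaces electrophilic substitution by directed ortho-metalation; it sets out from 3 and comes back at 4. Compound 3 with ethylene glycol (TsOH cat., toluene, Dean–Stark) gives 2-(5-bromo-2-fluorophenyl)-1,3-dioxolane F8. LDA (THF, −78 °C) removes the proton ortho to fluorine to give [5-bromo-3-(1,3-dioxolan-2-yl)-2-fluorophenyl]lithium F9, which is quenched at −78 °C with 1,2-dibromotetrachloroethane to give 2-(3,5-dibromo-2-fluorophenyl)-1,3-dioxolane F10. Hydrolysis with 2 M HCl in THF releases 4.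

**Further compounds**
F1 | step 3 | 2,4-dibromo-6-methoxybenzenediazonium hydrogensulfate | COc1cc(Br)cc(Br)c1[N+]#N.OS(=O)(=O)[O-]
F2 | step 3 | 1,5-dibromo-2-iodo-3-methoxybenzene | COc1cc(Br)cc(Br)c1I
F3 | step 3 | (2,4-dibromo-6-methoxyphenyl)(2,4,6-trimethoxyphenyl)iodonium 4-methylbenzenesulfonate | COc1cc(Br)cc(Br)c1[I+]c1c(OC)cc(OC)cc1OC.Cc1ccc(cc1)S(=O)(=O)[O-]
F4 | step 3 | 1,2,3-tribromo-4-(2,4-dibromo-6-methoxyphenoxy)-5-methoxybenzene | COc1cc(Br)cc(Br)c1Oc1c(OC)cc(Br)c(Br)c1Br
F5 | step 4 | 1-[3,5-dibromo-2-(2,3,4-tribromo-6-methoxyphenoxy)phenyl]ethan-1-ol (racemic) | CC(O)c1cc(Br)cc(Br)c1Oc1c(OC)cc(Br)c(Br)c1Br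
F6 | step 4 | 1-[3,5-dibromo-2-(2,3,4-tribromo-6-methoxyphenoxy)phenyl]ethan-1-one | CC(=O)c1cc(Br)cc(Br)c1Oc1c(OC)cc(Br)c(Br)c1Br
F7 | step 4 | 3,5-dibromo-2-(2,3,4-tribromo-6-methoxyphenoxy)phenyl acetate | CC(=O)Oc1cc(Br)cc(Br)c1Oc1c(OC)cc(Br)c(Br)c1Br
F8 | step 2 | 2-(5-bromo-2-fluorophenyl)-1,3-dioxolane | Fc1ccc(Br)cc1C1OCCO1
F9 | step 2 | [5-bromo-3-(1,3-dioxolan-2-yl)-2-fluorophenyl]lithium | [Li]c1cc(Br)cc(C2OCCO2)c1F
F10 | step 2 | 2-(3,5-dibromo-2-fluorophenyl)-1,3-dioxolane | Fc1c(Br)cc(Br)cc1C1OCCO1
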